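0.498 h per turnover at 5 mM of L, 0.800 h at 11 mM: with these two figures, read from the last points of the eta and delta runs, I opened the meeting on the flask.

| flask | E | X | L | remark | time |
|---|---|---|---|---|---|
| eta | 1.5 M | 2.7 M | 5 mM | run made earlier |  |
| delta | 1.5 M | 2.7 M | 11 mM | run made earlier |  |
| flask | 1.5 M | 2.70 M | 7.5 mM |  | 30 h |

| run | time / h | J / % |
|---|---|---|
| eta | 1.50 | 0 |
| eta | 5.00 | 0 |
| eta | 8.00 | 4.6 |
| eta | 12.0 | 7.6 |
| eta | 20.0 | 13.0 |
| eta | 25.0 | 17.7 |
| eta | 30.0 | 20.1 |
| delta | 4.00 | 2.5 |
| delta | 8.00 | 8.3 |
| delta | 12.0 | 11.1 |
| delta | 15.0 | 12.8 |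
| delta | 20.0 | 18.4 |
| delta | 25.0 | 23.7 |
| delta | 30.0 | 27.5 |

(standard deviation of a reading: 1 percentage point)

- solid, in amounts per volume of the solution: X
- at the start none of X is in solution

1. how much J there is at 30 h, in percent of the E charged
2. the change that raises the amount of J at 30 h, in percent of the E charged most ("none" if none brings more than 2 percentage points) (west / south / north-east / none)
3. amount of J at 30 h, in percent of the E charged, after north-east

- west: doubling the solubility of X, all else as stated
- south: doubling the dissolution coefficient of X, all else as stated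
- north-east: doubling the amount of L, all else as stated

I argued that each L worked more slowly where more L was charged, and I read this as L sharing a supply, the dissolving X, so that the time per turnover should climb along a line in cL. Both figures rest on single readings with a scatter of 1 percentage point. That line gave me 0.624 h at 7.5 mM, this being the turnover time: the hours one charged L spends per J made, t·cL/cJ, lag included, the inverse of the mean turnover frequency. Turned round, it gave me 24.1% for the flask. For north-east, beyond the runs, I extended the line to 1.00 h, hence 30.0%.

The forecast, tabled next, stood at 23.8% and 29.5% and named west, holding that “solubility sets the dissolved X level, so it enters both terms”. I had no turnover figure for west or south, and the meeting minuted the forecast's choice.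

The flask gave 23.9%, 28.9% after north-east, and west as best, gaining 20 points against 13 points for south and 5 points for north-east.

    G + L → Z (k = 49.0 M⁻¹ h⁻¹)
    E + Z ⇌ Q (K = 0.680 M⁻¹, k = 610 M⁻¹ h⁻¹)
    Q → D (k = 59.0 h⁻¹)
    D → L + J (k = 12.0 h⁻¹)
    X ⇌ G, rate k5*(cs5 - [G]) while solid is left; crystals form when [G] > cs5 (solubility = 0.180 M, k = 0.0970 h⁻¹)

The flask's turnover time comes to 0.628 h. Carried to the neighbour flask, with cE cut to 0.38 M, 0.624 h gives 95.0% J; that flask stores 83.3%, a turnover time of 0.711 h, longer than in the flask. At 30.0 h the neighbour flask holds 16.4% of its E unbound, and of its catalyst 38.3% as L, 1.99% as Q, 9.82% as D and 49.9% as Z.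

(All runs are calculated on assumed constants; scatter was added.)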